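**Plan**
- Retrosynthesis: the three aryl–CH2 bonds (C7–CH2 on the benzofuran, C2'–CH2 and C6'–CH2 on ring A) are cut together, each back to a 1,1-dimethylallyl ether on the neighbouring oxygen; C4' carries a bromine as a temporary blocking group.
- What makes this possible: each prenylated carbon (C7, C2', C6') is ortho to a phenolic oxygen (on C6, C3', C5'), and C7 lies on the C6–C7 bond, which has more double-bond character than C5–C6.
- The three O–CMe2 bonds are then cut to a bromo-triphenol, and furan ring C (O1–C2 and C2=C3) is cut to a salicyl phosphonium salt and an aroyl chloride.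
- Forward: rings A and B are bought intact and ring C is closed by an intramolecular acyl-Wittig reaction. Demethylation, threefold O-propargylation, semihydrogenation, the triple Claisen rearrangement and removal of the bromine follow.
- Stereochemistry: the target has no stereocentre and no E/Z-defined alkene (each alkene ends in CMe2), so nothing has to be set.

Key step: step 8

Remarks: Benzofuran locants are O1, C2, C3, C3a, C4–C7, C7a; ring A is the 2-aryl ring (C1'–C6'), ring B the benzo ring, ring C the furan ring. The methyl ethers 1 and 4 and the reagent 3-chloro-3-methylbut-1-yne are assumed to be purchasable. The methyl ethers are used because free phenols would be acylated in step 4.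

**Step 1**
Reactants: 1 2-hydroxy-4-methoxybenzaldehyde
Product: 2 2-(hydroxymethyl)-5-methoxyphenol
Conditions: NaBH4, MeOH, 0 °C
Reagents that add atoms: none
Why: Borohydride reduction of the aldehyde to the benzylic alcohol should be clean, since the phenol and the aryl ether do not react with NaBH4.

**Step 2**
Reactants: 2 2-(hydroxymethyl)-5-methoxyphenol
Product: 3 [(2-hydroxy-4-methoxyphenyl)methyl]triphenylphosphonium bromide
Conditions: PPh3·HBr, MeCN, reflux
Reagents that add atoms: triphenylphosphine hydrobromide, [Br-].c1ccc([PH+](c2ccccc2)c2ccccc2)cc1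
Why: Acid-promoted nucleophilic substitution of the ortho-hydroxybenzylic alcohol by triphenylphosphine (through its ortho-quinone methide) is the standard preparation of salicyl phosphonium salts.

**Step 3**
Reactants: 4 4-bromo-3,5-dimethoxybenzoic acid
Product: 5 4-bromo-3,5-dimethoxybenzoyl chloride
Conditions: (COCl)2, DMF (cat.), CH2Cl2, 0 °C to rt
Reagents that add atoms: oxalyl chloride, O=C(Cl)C(=O)Cl
Why: Acid chloride formation through the Vilsmeier-type chloroiminium catalyst leaves the methyl ethers and the aryl bromide untouched.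

**Step 4**
Reactants: 3 [(2-hydroxy-4-methoxyphenyl)methyl]triphenylphosphonium bromide; 5 4-bromo-3,5-dimethoxybenzoyl chloride
Product: 8 2-(4-bromo-3,5-dimethoxyphenyl)-6-methoxy-1-benzofuran, via O-aroyl phosphonium bromide 6 (not isolated), via phosphorus ylide 7 (not isolated)
Conditions: Et3N, toluene, reflux
Reagents that add atoms: none
Why: O-acylation of the phenol, deprotonation to the ylide and intramolecular Wittig olefination of the ester carbonyl close furan ring C (O1–C2 and C2=C3), the established acyl-Wittig route to 2-arylbenzofurans.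

**Step 5**
Reactants: 8 2-(4-bromo-3,5-dimethoxyphenyl)-6-methoxy-1-benzofuran
Product: 9 2-(4-bromo-3,5-dihydroxyphenyl)-1-benzofuran-6-ol
Conditions: BBr3, CH2Cl2, −78 °C to rt; then H2O
Reagents that add atoms: none
Why: Lewis-acid cleavage of aryl methyl ethers by BBr3 (bromide attack on the methyl of the O–boron complex) should free all three phenols, and the benzofuran and the aryl bromide tolerate the reagent.

**Step 6**
Reactants: 9 2-(4-bromo-3,5-dihydroxyphenyl)-1-benzofuran-6-ol
Product: 10 2-[4-bromo-3,5-bis(2-methylbut-3-yn-2-yloxy)phenyl]-6-(2-methylbut-3-yn-2-yloxy)-1-benzofuran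
Conditions: 3-chloro-3-methylbut-1-yne (4.5 equiv), DBU (5 equiv), CuCl2·2H2O (cat.), MeCN, 0 °C
Reagents that add atoms: 3-chloro-3-methylbut-1-yne, C#CC(C)(C)Cl
Why: In this copper-catalysed propargylic etherification, which consumes one molecule of the tertiary chloride per hydroxyl, the copper acetylide of the chloride ionises to a copper allenylidene that each phenoxide captures at the tertiary carbon, at a temperature well below that at which aryl propargyl ethers cyclise to chromenes.

**Step 7**
Reactants: 10 2-[4-bromo-3,5-bis(2-methylbut-3-yn-2-yloxy)phenyl]-6-(2-methylbut-3-yn-2-yloxy)-1-benzofuran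
Product: 11 2-[4-bromo-3,5-bis(2-methylbut-3-en-2-yloxy)phenyl]-6-(2-methylbut-3-en-2-yloxy)-1-benzofuran
Conditions: H2 (1 atm), Pd/CaCO3 poisoned with Pb(OAc)2 (Lindlar catalyst), quinoline, EtOAc, rt
Reagents that add atoms: none
Why: Lindlar semihydrogenation of the terminal alkynes should stop at the vinyl stage, and the quinoline-poisoned catalyst should spare the aryl bromide and the benzofuran C2=C3 bond.

**Step 8**
Reactants: 11 2-[4-bromo-3,5-bis(2-methylbut-3-en-2-yloxy)phenyl]-6-(2-methylbut-3-en-2-yloxy)-1-benzofuran
Product: 12 2-bromo-5-[6-hydroxy-7-(3-methylbut-2-enyl)-1-benzofuran-2-yl]-4,6-bis(3-methylbut-2-enyl)benzene-1,3-diol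
Conditions: PhNEt2 (degassed), 140 °C, argon
Reagents that add atoms: none
Why: Each 1,1-dimethylallyl aryl ether should undergo a concerted [3,3] sigmatropic shift (aromatic Claisen rearrangement) through a chair-like transition state to an ortho-cyclohexadienone that tautomerises to the phenol; the closest known case is the thermal conversion of 1,1-dimethylallyl phenyl ethers into ortho-prenylphenols, which the gem-dimethyl group accelerates. The allyl unit is transposed, so the former vinyl CH2 becomes the benzylic carbon and the three new bonds C7–CH2, C2'–CH2 and C6'–CH2 carry linear prenyl groups. No ring is closed and no stereocentre is created. The step needs site selectivity at three places: on ring A the C4' bromine leaves each ether a single hydrogen-bearing ortho carbon, because a shift onto the brominated carbon gives a dienone that cannot enolise and reverts. On the benzofuran the C6 ether is expected to move to C7 and not C5 because the C6–C7 bond has the greater double-bond character, as 7-allyloxycoumarins and 2-naphthyl allyl ethers rearrange to the angular position. The weakly basic amine solvent scavenges traces of acid that would cleave the tertiary ethers or cyclise the ortho-prenylphenols to chromans.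

**Step 9**
Reactants: 12 2-bromo-5-[6-hydroxy-7-(3-methylbut-2-enyl)-1-benzofuran-2-yl]-4,6-bis(3-methylbut-2-enyl)benzene-1,3-diol
Product: 13 2-[4-bromo-3,5-bis(tert-butyldimethylsilyloxy)-2,6-bis(3-methylbut-2-enyl)phenyl]-6-(tert-butyldimethylsilyloxy)-7-(3-methylbut-2-enyl)-1-benzofuran
Conditions: TBSCl, imidazole, DMAP (cat.), DMF, 40 °C
Reagents that add atoms: tert-butyldimethylsilyl chloride, CC(C)(C)[Si](C)(C)Cl
Why: Imidazole-buffered O-silylation masks the three acidic phenols before the organolithium step without exposing the prenylphenols to acid.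

**Step 10**
Reactants: 13 2-[4-bromo-3,5-bis(tert-butyldimethylsilyloxy)-2,6-bis(3-methylbut-2-enyl)phenyl]-6-(tert-butyldimethylsilyloxy)-7-(3-methylbut-2-enyl)-1-benzofuran
Product: 16 5-[6-hydroxy-7-(3-methylbut-2-enyl)-1-benzofuran-2-yl]-4,6-bis(3-methylbut-2-enyl)benzene-1,3-diol, via C4'-aryllithium 14 (not isolated), via debrominated tris(silyl) ether 15 (not isolated)
Conditions: t-BuLi (2.2 equiv), Et2O, −78 °C; MeOH, −78 °C; then Bu4NF, AcOH, THF, 0 °C
Reagents that add atoms: none
Why: Bromine–lithium exchange with t-BuLi at −78 °C should outrun silyl migration and allylic deprotonation, methanol protonates C4', and acetic-acid-buffered fluoride desilylation then frees the three phenols without touching the prenyl groups.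

**Compound list**
1 | 2-hydroxy-4-methoxybenzaldehyde | COc1ccc(C=O)c(O)c1 | starting material
2 | 2-(hydroxymethyl)-5-methoxyphenol | COc1ccc(CO)c(O)c1 | intermediate
3 | [(2-hydroxy-4-methoxyphenyl)methyl]triphenylphosphonium bromide | COc1ccc(C[P+](c2ccccc2)(c2ccccc2)c2ccccc2)c(O)c1.[Br-] | intermediate
4 | 4-bromo-3,5-dimethoxybenzoic acid | COc1cc(C(=O)O)cc(OC)c1Br | starting material
5 | 4-bromo-3,5-dimethoxybenzoyl chloride | COc1cc(C(=O)Cl)cc(OC)c1Br | intermediate
6 | {[2-(4-bromo-3,5-dimethoxybenzoyloxy)-4-methoxyphenyl]methyl}triphenylphosphonium bromide | COc1ccc(C[P+](c2ccccc2)(c2ccccc2)c2ccccc2)c(OC(=O)c2cc(OC)c(Br)c(OC)c2)c1.[Br-] | intermediate (not isolated)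
7 | 5-methoxy-2-[(triphenyl-λ5-phosphanylidene)methyl]phenyl 4-bromo-3,5-dimethoxybenzoate | COc1ccc(C=P(c2ccccc2)(c2ccccc2)c2ccccc2)c(OC(=O)c2cc(OC)c(Br)c(OC)c2)c1 | intermediate (not isolated)
8 | 2-(4-bromo-3,5-dimethoxyphenyl)-6-methoxy-1-benzofuran | COc1ccc2cc(-c3cc(OC)c(Br)c(OC)c3)oc2c1 | intermediate
9 | 2-(4-bromo-3,5-dihydroxyphenyl)-1-benzofuran-6-ol | Oc1ccc2cc(-c3cc(O)c(Br)c(O)c3)oc2c1 | intermediate
10 | 2-[4-bromo-3,5-bis(2-methylbut-3-yn-2-yloxy)phenyl]-6-(2-methylbut-3-yn-2-yloxy)-1-benzofuran | C#CC(C)(C)Oc1ccc2cc(-c3cc(OC(C)(C)C#C)c(Br)c(OC(C)(C)C#C)c3)oc2c1 | intermediate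
11 | 2-[4-bromo-3,5-bis(2-methylbut-3-en-2-yloxy)phenyl]-6-(2-methylbut-3-en-2-yloxy)-1-benzofuran | C=CC(C)(C)Oc1ccc2cc(-c3cc(OC(C)(C)C=C)c(Br)c(OC(C)(C)C=C)c3)oc2c1 | intermediate
12 | 2-bromo-5-[6-hydroxy-7-(3-methylbut-2-enyl)-1-benzofuran-2-yl]-4,6-bis(3-methylbut-2-enyl)benzene-1,3-diol | CC(C)=CCc1c(O)c(Br)c(O)c(CC=C(C)C)c1-c1cc2ccc(O)c(CC=C(C)C)c2o1 | intermediate
13 | 2-[4-bromo-3,5-bis(tert-butyldimethylsilyloxy)-2,6-bis(3-methylbut-2-enyl)phenyl]-6-(tert-butyldimethylsilyloxy)-7-(3-methylbut-2-enyl)-1-benzofuran | CC(C)=CCc1c(O[Si](C)(C)C(C)(C)C)c(Br)c(O[Si](C)(C)C(C)(C)C)c(CC=C(C)C)c1-c1cc2ccc(O[Si](C)(C)C(C)(C)C)c(CC=C(C)C)c2o1 | intermediate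
14 | {2,6-bis(tert-butyldimethylsilyloxy)-4-[6-(tert-butyldimethylsilyloxy)-7-(3-methylbut-2-enyl)-1-benzofuran-2-yl]-3,5-bis(3-methylbut-2-enyl)phenyl}lithium | CC(C)=CCc1c(O[Si](C)(C)C(C)(C)C)c([Li])c(O[Si](C)(C)C(C)(C)C)c(CC=C(C)C)c1-c1cc2ccc(O[Si](C)(C)C(C)(C)C)c(CC=C(C)C)c2o1 | intermediate (not isolated)
15 | 2-[3,5-bis(tert-butyldimethylsilyloxy)-2,6-bis(3-methylbut-2-enyl)phenyl]-6-(tert-butyldimethylsilyloxy)-7-(3-methylbut-2-enyl)-1-benzofuran | CC(C)=CCc1c(O[Si](C)(C)C(C)(C)C)cc(O[Si](C)(C)C(C)(C)C)c(CC=C(C)C)c1-c1cc2ccc(O[Si](C)(C)C(C)(C)C)c(CC=C(C)C)c2o1 | intermediate (not isolated)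
16 | 5-[6-hydroxy-7-(3-methylbut-2-enyl)-1-benzofuran-2-yl]-4,6-bis(3-methylbut-2-enyl)benzene-1,3-diol | CC(C)=CCc1c(O)cc(O)c(CC=C(C)C)c1-c1cc2ccc(O)c(CC=C(C)C)c2o1 | target

**Step count**
Total steps: 10. Longest linear sequence: 9 steps (1, 2, 4, 5, 6, 7, 8, 9, 10).

**Steps most likely to fail**

Step 8. The ether on C6 may shift to C5 in competition with C7, and the tertiary ethers may fragment thermally with loss of isoprene before they rearrange, above all next to the crowded C1' position. The fallback sets out from triphenol 9 and moves the prenyl termini to a later olefin metathesis. O-Allylation with allyl bromide and K2CO3 in refluxing acetone should give 2-[4-bromo-3,5-bis(prop-2-enyloxy)phenyl]-6-(prop-2-enyloxy)-1-benzofuran F1. Primary allyl ethers cannot lose a diene and are well known to rearrange to the angular position of such bicyclic phenols, so heating F1 in PhNEt2 at about 195 °C should give 2-bromo-5-[6-hydroxy-7-(prop-2-enyl)-1-benzofuran-2-yl]-4,6-bis(prop-2-enyl)benzene-1,3-diol F2. Threefold cross-metathesis of F2 with excess 2-methylbut-2-ene and the second-generation Grubbs catalyst (H2IMes)(PCy3)Cl2Ru=CHPh in CH2Cl2 at 40 °C then turns each allyl into a prenyl group. The fallback comes back to the route at compound 12.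

Step 6. Etherification may stall at the two phenols flanked by bromine, leaving mixtures of partly alkylated phenols. The fallback sets out from triphenol 9 and installs the alkene oxidation level directly by a Tsuji–Trost O-allylation. 2-Methylbut-3-en-2-ol is deprotonated with n-BuLi in THF at −78 °C and acylated with isobutyl chloroformate to give 2-methylbut-3-en-2-yl 2-methylpropyl carbonate F3. Treatment of 9 with F3 and catalytic Pd(PPh3)4 in THF at 0 °C should deliver the phenoxides to the more substituted terminus of the dimethylallyl palladium complex under kinetic control. At this temperature the hindered, electron-rich aryl bromide should not undergo oxidative addition to zerovalent palladium. The fallback comes back at compound 11 and makes step 7 unnecessary.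

Step 10. Silicon may migrate from oxygen to the lithiated C4' (retro-Brook rearrangement) faster than protonation, or the exchange at the doubly flanked bromide may be incomplete. The fallback sets out from compound 13 and replaces the aryllithium by an aryl radical: Bu3SnH and AIBN in toluene at 90 °C should reduce the C–Br bond in a radical chain. The C4' radical has no alkene within reach for cyclisation, because the prenyl groups on ring A are meta to it. This fallback makes no new compound (F0) and comes back at compound 15, now isolated, which is desilylated with Bu4NF and AcOH as in the last stage of step 10.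

**Further compounds**
F1 | step 8 | 2-[4-bromo-3,5-bis(prop-2-enyloxy)phenyl]-6-(prop-2-enyloxy)-1-benzofuran | C=CCOc1ccc2cc(-c3cc(OCC=C)c(Br)c(OCC=C)c3)oc2c1
F2 | step 8 | 2-bromo-5-[6-hydroxy-7-(prop-2-enyl)-1-benzofuran-2-yl]-4,6-bis(prop-2-enyl)benzene-1,3-diol | C=CCc1c(O)c(Br)c(O)c(CC=C)c1-c1cc2ccc(O)c(CC=C)c2o1
F3 | step 6 | 2-methylbut-3-en-2-yl 2-methylpropyl carbonate | C=CC(C)(C)OC(=O)OCC(C)C
F0 | step 10 | none | none
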